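**Plan**

- Retrosynthesis (spongian numbering): the C16 acetate, the C15 aldehyde and the C17 ester are unravelled last. Ring C is cut at C8–C14 and C12–C13 (intramolecular Diels–Alder; the dienophile is tethered as a C17–O–C15 ester, a γ-lactone that is not in the target). Then C8–C17 (Stille), then ring B at C9–C10 together with ring A at C4–C5 in one cationic event, then C6–C7 (dianion/epoxide).
- Forward: a 1,2,2-trimethylcyclopentane from camphoric anhydride carries the carbinol carbon C5. In step 6 the five-membered ring grows into ring A (C1–C5, C10) by a 1,2-shift and the tethered β-diketone closes ring B. Ring C follows by the tethered [4+2]; the lactone is opened, C11 reduced, the C16/O11 lactol acetylated and C15 unmasked last.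
- Enabling feature: in ring A the CMe2 carbon C4 and the methyl-bearing quaternary C10 are both bonded to the ring-fusion CH C5. A C5 cation next to a cyclopentane made of C10, C4, C3, C2, C1 can therefore take C4 from C10; this gives the gem-dimethylcyclohexane and leaves the cation on C10, exactly where ring B must close onto C9.
- Stereochemistry: C5 from a CBS reduction and the stereospecific anti shift; C10 and C9 from the chair closure (trans-decalin); C8, C13, C14 from the Diels–Alder step (α-face attack anti to C20, cis-lactone tether, Z-dienophile); C11 from α-face hydride attack; C16 from exo acetylation. The camphor-derived quaternary centre is erased on purpose (it becomes the planar C10 cation).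

Key step: step 6

**Remarks on the chemistry**

- Numbering and descriptors: C1–C5/C10 = ring A, C5–C10 = ring B, C8, C9, C11–C14 = ring C; C15 on C14, C16 on C13, C17 on C8, C18/C19 on C4, C20 on C10; β = the face of C20.
- Compound 11 is drawn as the keto tautomer (it should exist mainly as the enol). The E/Z geometry of 10 is lost on ionisation, so either isomer serves. Lactol 24 is drawn as the exo anomer.
- Compounds 1, 8 and 15 are taken as commercial.

**Route**

Step 1
Reactants: 1 (1R,3S)-camphoric anhydride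
Product: 3 (1R)-1,2,2-trimethylcyclopentane-1-carboxylic acid, via Barton ester 2 (not isolated)
Conditions: 2-mercaptopyridine N-oxide sodium salt, DMAP (cat.), CH2Cl2, rt, dark; then t-BuSH, hν (W lamp), rt; 1 M HCl
Reagents that add atoms: none
Why: Barton reductive decarboxylation, in which the thiohydroxamate should open the anhydride at the less hindered carbonyl (on the CH carbon) and the secondary radical formed on photolysis is reduced by the thiol, leaving the quaternary centre untouched.

Step 2
Reactants: 3 (1R)-1,2,2-trimethylcyclopentane-1-carboxylic acid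
Product: 4 1-[(1R)-1,2,2-trimethylcyclopentyl]ethan-1-one
Conditions: MeLi (2.5 equiv), Et2O, 0 °C → rt; 1 M HCl (inverse quench)
Reagents that add atoms: methyllithium [Li]C
Why: Ketone synthesis from a carboxylic acid and an organolithium, where the dilithio gem-diolate resists a second addition and collapses to the methyl ketone on quench.

Step 3
Reactants: 4 1-[(1R)-1,2,2-trimethylcyclopentyl]ethan-1-one
Product: 5 2-bromo-1-[(1R)-1,2,2-trimethylcyclopentyl]ethan-1-one
Conditions: Br2, MeOH, 0 °C → rt
Reagents that add atoms: bromine BrBr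
Why: Acid-mediated α-bromination through the enol, the methyl group being the only enolisable position.

Step 4
Reactants: 5 2-bromo-1-[(1R)-1,2,2-trimethylcyclopentyl]ethan-1-one
Product: 7 (2R)-2-[(1R)-1,2,2-trimethylcyclopentyl]oxirane, via bromohydrin 6 (not isolated)
Conditions: (R)-Me-CBS (10 mol %), BH3·SMe2, THF, −20 °C; then 2 M NaOH, rt
Reagents that add atoms: none
Why: Corey–Bakshi–Shibata reduction (tert-alkyl as large group, CH2Br as small group) should set the carbinol centre (future C5) under reagent control, and the intramolecular Williamson closure to the epoxide does not touch it.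

Step 5
Reactants: 7 (2R)-2-[(1R)-1,2,2-trimethylcyclopentyl]oxirane; 8 pentane-2,4-dione
Product: 10 (E)-1-{(5S)-5-[(1R)-1,2,2-trimethylcyclopentyl]oxolan-2-ylidene}propan-2-one, via hydroxy diketone 9 (not isolated)
Conditions: 8, NaH then n-BuLi, THF, 0 °C; 7, 0 → 40 °C; 1 M HCl; then TsOH (cat.), 4 Å MS, CH2Cl2, rt
Reagents that add atoms: none
Why: γ-Alkylation of the 1,3-diketone dianion at the unhindered CH2 of the epoxide, then acid-catalysed hemiketalisation and dehydration to the conjugated 2-alkylidene tetrahydrofuran, with the C–O bond at the stereocentre never broken.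

Step 6
Reactants: 10 (E)-1-{(5S)-5-[(1R)-1,2,2-trimethylcyclopentyl]oxolan-2-ylidene}propan-2-one
Product: 11 (1S,4aS,8aS)-1-acetyl-5,5,8a-trimethyloctahydronaphthalen-2(1H)-one
Conditions: SnCl4 (2 equiv), 2,6-di-tert-butyl-4-methylpyridine (0.3 equiv), CH2Cl2, −78 → 0 °C; aq. NaHCO3
Reagents that add atoms: none
Why: Proposed new method: SnCl4 binds the vinylogous ester carbonyl, the C5–O bond ionises with concerted anti 1,2-shift of the CMe2 carbon C4 from C10 to C5 (Wagner–Meerwein enlargement of the cyclopentane to ring A, driven by loss of ring strain and formation of the tertiary C10 cation), and the tin β-diketonate released in the same act attacks C10 through C9. The closest known reaction types are the Wagner–Meerwein/Demjanov ring expansion of cyclopentylcarbinyl cations, the Lewis-acid 1,3 O-to-C rearrangement of alkyl enol ethers, and the SnCl4 cyclisation of β-dicarbonyl-terminated cyclohexyl cations to trans-fused 2-acyl decalones; here they are joined in one step on a substrate class not yet used for it. Ring A is not closed but grows from five to six atoms by the shift, and ring B closes by 6-(enolendo) attack of C9 on the C10 cation through a chair. C5 is fixed by inversion at the CBS-derived carbinol carbon, C10 by attack trans to C6 with the side chain equatorial (trans-decalin, axial C20), and C9 is thermodynamic because it is enolisable. The step needs migration of C4 rather than C1 or CH3 (the tertiary alkyl carbon has the highest migratory aptitude and only a ring bond relieves strain), C- rather than O-capture (an O-alkylated enol ether would re-ionise under SnCl4), and capture faster than proton loss from the cation, which the low temperature and the hindered pyridine base are meant to secure.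

Step 7
Reactants: 11 (1S,4aS,8aS)-1-acetyl-5,5,8a-trimethyloctahydronaphthalen-2(1H)-one
Product: 12 (4aS,8aS)-1-acetyl-5,5,8a-trimethyl-3,4,4a,5,6,7,8,8a-octahydronaphthalen-2-yl trifluoromethanesulfonate
Conditions: NaH, PhNTf2, THF, 0 °C → rt; 1 M HCl
Reagents that add atoms: N-phenylbis(trifluoromethanesulfonimide) O=S(=O)(N(c1ccccc1)S(=O)(=O)C(F)(F)F)C(F)(F)F
Why: O-Sulfonylation of the sodium diketonate (enol triflate formation), expected at the ring oxygen because the exocyclic enol triflate would suffer A(1,3) strain against the quaternary C10.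

Step 8
Reactants: 12 (4aS,8aS)-1-acetyl-5,5,8a-trimethyl-3,4,4a,5,6,7,8,8a-octahydronaphthalen-2-yl trifluoromethanesulfonate
Product: 13 (4aS,8aS)-1-{1-[(tert-butyldimethylsilyl)oxy]ethenyl}-5,5,8a-trimethyl-3,4,4a,5,6,7,8,8a-octahydronaphthalen-2-yl trifluoromethanesulfonate
Conditions: TBSOTf, Et3N, CH2Cl2, 0 °C
Reagents that add atoms: tert-butyldimethylsilyl trifluoromethanesulfonate CC(C)(C)[Si](C)(C)OS(=O)(=O)C(F)(F)F
Why: Soft enolisation and O-silylation at the acetyl CH3 (the only α-position with hydrogen) gives the 2-silyloxy diene and masks the ketone before the C17 hydroxyl arrives, which avoids hemiketal and furan formation.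

Step 9
Reactants: 13 (4aS,8aS)-1-{1-[(tert-butyldimethylsilyl)oxy]ethenyl}-5,5,8a-trimethyl-3,4,4a,5,6,7,8,8a-octahydronaphthalen-2-yl trifluoromethanesulfonate
Product: 14 [(4aS,8aS)-1-{1-[(tert-butyldimethylsilyl)oxy]ethenyl}-5,5,8a-trimethyl-3,4,4a,5,6,7,8,8a-octahydronaphthalen-2-yl]methanol
Conditions: Bu3SnCH2OH, Pd(PPh3)4 (10 mol %), LiCl, 1,4-dioxane, 95 °C
Reagents that add atoms: (tributylstannyl)methanol CCCC[Sn](CCCC)(CCCC)CO
Why: Stille hydroxymethylation of the alkenyl triflate installs C17 with its oxygen under neutral conditions that the silyl enol ether tolerates.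

Step 10
Reactants: 15 3,3-diethoxyprop-1-yne
Product: 16 4,4-diethoxybut-2-ynoic acid
Conditions: n-BuLi, THF, −78 °C; CO2; 1 M HCl
Reagents that add atoms: carbon dioxide O=C=O
Why: Carboxylation of the lithium acetylide.

Step 11
Reactants: 14 [(4aS,8aS)-1-{1-[(tert-butyldimethylsilyl)oxy]ethenyl}-5,5,8a-trimethyl-3,4,4a,5,6,7,8,8a-octahydronaphthalen-2-yl]methanol; 16 4,4-diethoxybut-2-ynoic acid
Product: 17 [(4aS,8aS)-1-{1-[(tert-butyldimethylsilyl)oxy]ethenyl}-5,5,8a-trimethyl-3,4,4a,5,6,7,8,8a-octahydronaphthalen-2-yl]methyl 4,4-diethoxybut-2-ynoate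
Conditions: DCC, DMAP (cat.), CH2Cl2, −20 → 0 °C
Reagents that add atoms: none
Why: Steglich esterification of the primary allylic alcohol builds the temporary C17–O–C15 tether, with C16 already at the aldehyde oxidation level as its acetal.

Step 12
Reactants: 17 [(4aS,8aS)-1-{1-[(tert-butyldimethylsilyl)oxy]ethenyl}-5,5,8a-trimethyl-3,4,4a,5,6,7,8,8a-octahydronaphthalen-2-yl]methyl 4,4-diethoxybut-2-ynoate
Product: 18 [(4aS,8aS)-1-{1-[(tert-butyldimethylsilyl)oxy]ethenyl}-5,5,8a-trimethyl-3,4,4a,5,6,7,8,8a-octahydronaphthalen-2-yl]methyl (2Z)-4,4-diethoxybut-2-enoate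
Conditions: H2 (1 atm), Lindlar catalyst, quinoline, EtOAc, rt
Reagents that add atoms: none
Why: Lindlar semihydrogenation should give the (Z)-enoate by syn addition while the hindered silyloxy diene and the acetal stay intact.

Step 13
Reactants: 18 [(4aS,8aS)-1-{1-[(tert-butyldimethylsilyl)oxy]ethenyl}-5,5,8a-trimethyl-3,4,4a,5,6,7,8,8a-octahydronaphthalen-2-yl]methyl (2Z)-4,4-diethoxybut-2-enoate
Product: 20 keto lactone acetal (11-oxo tricycle with the C15(=O)–O–C17 γ-lactone cis-fused at C8/C14 and a 13β-diethoxymethyl group; 5α-H, 9α-H, 10β-CH3, 13α-H, 14α-H), via silyl enol ether cycloadduct 19 (not isolated)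
Conditions: PhMe (0.01 M), BHT, 150 °C (sealed tube); then TBAF, AcOH, THF, 0 °C
Reagents that add atoms: none
Why: Ester-tethered intramolecular Diels–Alder reaction of the 2-silyloxy diene, in which the dienophile should add to the α-face (anti to C20), the three-atom tether from the inside substituent C17 forces the cis-fused lactone (C15 cis to C17) and the Z-alkene places C16 cis to C15, so C8, C14 and C13 are set together; desilylation then gives the C11 ketone with protonation at C9 to the trans B/C junction (epimerisable).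

Step 14
Reactants: 20 keto lactone acetal
Product: 21 hydroxy Weinreb amide (11-oxo; 8β-CH2OH; 14β-C(O)N(OMe)Me; 13β-CH(OEt)2)
Conditions: MeNH(OMe)·HCl, AlMe3, CH2Cl2, 0 °C → rt; Rochelle salt
Reagents that add atoms: N,O-dimethylhydroxylamine hydrochloride CNOC.Cl
Why: Weinreb aminolysis of the γ-lactone with the aluminium amide cleaves the temporary ring, freeing the C17 hydroxyl and leaving C15 as an amide that later gives the aldehyde without over-reduction.

Step 15
Reactants: 21 hydroxy Weinreb amide
Product: 22 17-O-(3-methylbutanoyl) derivative of 21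
Conditions: 3-methylbutanoyl chloride, pyridine, DMAP (cat.), CH2Cl2, 0 °C → rt
Reagents that add atoms: 3-methylbutanoyl chloride CC(C)CC(=O)Cl
Why: DMAP-catalysed acylation of the only hydroxyl group, done at once so that the hydroxy amide cannot relactonise.

Step 16
Reactants: 22 17-O-(3-methylbutanoyl) derivative of 21
Product: 24 lactol (11β,16-epoxy-16-ol, exo-OH; 14β-Weinreb amide; 17-O-isovalerate), via hydroxy acetal 23 (not isolated)
Conditions: NaBH4, CeCl3·7H2O, MeOH, 0 °C → rt; then 1 M HCl, THF, 40 °C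
Reagents that add atoms: water O
Why: Luche-type borohydride reduction should deliver hydride to the C11 ketone from the α-face (the β-face is blocked by the 1,3-diaxial C20 and C17 groups) to give the axial 11β-alcohol, and acid hydrolysis of the 1,3-diaxial acetal is trapped as the bridged lactol; ester and Weinreb amide are stable to both reagents.

Step 17
Reactants: 24 lactol
Product: 25 16-exo-acetate of 24
Conditions: Ac2O, pyridine, DMAP (cat.), CH2Cl2, 0 °C → rt
Reagents that add atoms: acetic anhydride CC(=O)OC(C)=O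
Why: Acetylation of the equilibrating lactol should take place on the exo face, away from the C8–C9–C14 bridge and the C17 acyloxymethyl group, which is also the more stable acetate.

Step 18
Reactants: 25 16-exo-acetate of 24
Product: 26 target CNP0331370.1
Conditions: Cp2Zr(H)Cl (2 equiv), THF, rt, 20 min; H2O/SiO2
Reagents that add atoms: none
Why: Schwartz reduction of the Weinreb amide to the aldehyde through a stable zirconated hemiaminal is chemoselective over the two esters, and unmasking C15 last prevents acetal formation between C15 and the C16 lactol.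

**Compound list**

1 | (1R,3S)-camphoric anhydride | C[C@]12CC[C@H](C(=O)OC1=O)C2(C)C | starting material
2 | Barton ester: (1R,3S)-1,2,2-trimethyl-3-{[(2-thioxopyridin-1(2H)-yl)oxy]carbonyl}cyclopentane-1-carboxylic acid (sodium salt in the flask) | C[C@@]1(C(=O)O)CC[C@H](C(=O)On2ccccc2=S)C1(C)C | intermediate
3 | (1R)-1,2,2-trimethylcyclopentane-1-carboxylic acid | C[C@@]1(C(=O)O)CCCC1(C)C | intermediate
4 | 1-[(1R)-1,2,2-trimethylcyclopentyl]ethan-1-one | CC(=O)[C@]1(C)CCCC1(C)C | intermediate
5 | 2-bromo-1-[(1R)-1,2,2-trimethylcyclopentyl]ethan-1-one | BrCC(=O)[C@]1(C)CCCC1(C)C | intermediate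
6 | bromohydrin: (1R)-2-bromo-1-[(1R)-1,2,2-trimethylcyclopentyl]ethan-1-ol | BrC[C@H](O)[C@]1(C)CCCC1(C)C | intermediate
7 | (2R)-2-[(1R)-1,2,2-trimethylcyclopentyl]oxirane | C1O[C@@H]1[C@]2(C)CCCC2(C)C | intermediate
8 | pentane-2,4-dione | CC(=O)CC(C)=O | starting material
9 | hydroxy diketone: (7S)-7-hydroxy-7-[(1R)-1,2,2-trimethylcyclopentyl]heptane-2,4-dione | CC(=O)CC(=O)CC[C@H](O)[C@]1(C)CCCC1(C)C | intermediate
10 | (E)-1-{(5S)-5-[(1R)-1,2,2-trimethylcyclopentyl]oxolan-2-ylidene}propan-2-one | CC(=O)/C=C1\CC[C@H](O1)[C@]2(C)CCCC2(C)C | intermediate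
11 | (1S,4aS,8aS)-1-acetyl-5,5,8a-trimethyloctahydronaphthalen-2(1H)-one (trans-decalin, keto form of the enolised β-diketone) | CC(=O)[C@H]1C(=O)CC[C@H]2C(C)(C)CCC[C@]12C | intermediate
12 | (4aS,8aS)-1-acetyl-5,5,8a-trimethyl-3,4,4a,5,6,7,8,8a-octahydronaphthalen-2-yl trifluoromethanesulfonate | CC(=O)C1=C(OS(=O)(=O)C(F)(F)F)CC[C@H]2C(C)(C)CCC[C@]12C | intermediate
13 | (4aS,8aS)-1-{1-[(tert-butyldimethylsilyl)oxy]ethenyl}-5,5,8a-trimethyl-3,4,4a,5,6,7,8,8a-octahydronaphthalen-2-yl trifluoromethanesulfonate | C=C(O[Si](C)(C)C(C)(C)C)C1=C(OS(=O)(=O)C(F)(F)F)CC[C@H]2C(C)(C)CCC[C@]12C | intermediate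
14 | [(4aS,8aS)-1-{1-[(tert-butyldimethylsilyl)oxy]ethenyl}-5,5,8a-trimethyl-3,4,4a,5,6,7,8,8a-octahydronaphthalen-2-yl]methanol | C=C(O[Si](C)(C)C(C)(C)C)C1=C(CO)CC[C@H]2C(C)(C)CCC[C@]12C | intermediate
15 | 3,3-diethoxyprop-1-yne | CCOC(OCC)C#C | starting material
16 | 4,4-diethoxybut-2-ynoic acid | CCOC(OCC)C#CC(=O)O | intermediate
17 | [(4aS,8aS)-1-{1-[(tert-butyldimethylsilyl)oxy]ethenyl}-5,5,8a-trimethyl-3,4,4a,5,6,7,8,8a-octahydronaphthalen-2-yl]methyl 4,4-diethoxybut-2-ynoate | C=C(O[Si](C)(C)C(C)(C)C)C1=C(COC(=O)C#CC(OCC)OCC)CC[C@H]2C(C)(C)CCC[C@]12C | intermediate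
18 | [(4aS,8aS)-1-{1-[(tert-butyldimethylsilyl)oxy]ethenyl}-5,5,8a-trimethyl-3,4,4a,5,6,7,8,8a-octahydronaphthalen-2-yl]methyl (2Z)-4,4-diethoxybut-2-enoate | C=C(O[Si](C)(C)C(C)(C)C)C1=C(COC(=O)/C=C\C(OCC)OCC)CC[C@H]2C(C)(C)CCC[C@]12C | intermediate
19 | silyl enol ether cycloadduct: Δ9(11) 11-O-TBS enol ether of 20 (cis C15(=O)–O–C17 γ-lactone at C8/C14, 13β-CH(OEt)2, 5α-H, 10β-CH3, 13α-H, 14α-H) | CC(C)(C)[Si](C)(C)OC1=C2[C@@]3(C)CCCC(C)(C)[C@@H]3CC[C@]24COC(=O)[C@@H]4[C@H](C(OCC)OCC)C1 | intermediate
20 | keto lactone acetal: 11-oxo tricycle with cis C15(=O)–O–C17 γ-lactone and 13β-diethoxymethyl group (5α-H, 9α-H, 10β-CH3, 13α-H, 14α-H) | O=C1C[C@@H](C(OCC)OCC)[C@H]2C(=O)OC[C@@]32CC[C@H]4C(C)(C)CCC[C@]4(C)[C@@H]13 | intermediate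
21 | hydroxy Weinreb amide: 11-oxo, 8β-CH2OH, 14β-C(O)N(OMe)Me, 13β-CH(OEt)2 (ring fusions as in 20) | O=C1C[C@@H](C(OCC)OCC)[C@@H](C(=O)N(C)OC)[C@]2(CO)CC[C@H]3C(C)(C)CCC[C@]3(C)[C@@H]12 | intermediate
22 | 17-O-(3-methylbutanoyl) derivative of 21 | O=C1C[C@@H](C(OCC)OCC)[C@@H](C(=O)N(C)OC)[C@]2(COC(=O)CC(C)C)CC[C@H]3C(C)(C)CCC[C@]3(C)[C@@H]12 | intermediate
23 | hydroxy acetal: 11β-alcohol of 22 | O[C@H]1C[C@@H](C(OCC)OCC)[C@@H](C(=O)N(C)OC)[C@]2(COC(=O)CC(C)C)CC[C@H]3C(C)(C)CCC[C@]3(C)[C@@H]12 | intermediate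
24 | lactol: 11β,16-epoxy-16-ol (exo-OH) with 14β-C(O)N(OMe)Me and 8β-CH2O-(3-methylbutanoyl) | O[C@H]1O[C@H]2C[C@@H]1[C@@H](C(=O)N(C)OC)[C@]1(COC(=O)CC(C)C)CC[C@H]3C(C)(C)CCC[C@]3(C)[C@@H]21 | intermediate
25 | 16-exo-acetate of 24 | CC(=O)O[C@H]1O[C@H]2C[C@@H]1[C@@H](C(=O)N(C)OC)[C@]1(COC(=O)CC(C)C)CC[C@H]3C(C)(C)CCC[C@]3(C)[C@@H]21 | intermediate
26 | CNP0331370.1: 16-exo-acetoxy-11β,16-epoxy lactol acetate with 14β-CHO and 8β-CH2O-(3-methylbutanoyl) on the trans-anti-trans 4,4,10-trimethylperhydrophenanthrene core | CC(=O)O[C@H]1O[C@H]2C[C@@H]1[C@@H](C=O)[C@]1(COC(=O)CC(C)C)CC[C@H]3C(C)(C)CCC[C@]3(C)[C@@H]21 | target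

**Step count and risks**

Total step count: 18. Longest linear sequence: 17 (steps 1–9 and 11–18; step 10 is a one-step side branch).

Steps most likely to fail:

1. Step 6 (Proposed new method). The cyclohexyl cation may lose the C5 proton and re-enter by protonation, which would erode the enantiomeric purity, or ring B closure may lag behind elimination. The fallback sets out from 10 and splits the event into known reactions. Under protic conditions (TfOH cat., (CF3)2CHOH, 0 °C) the same Wagner–Meerwein ring expansion followed by loss of the C5 proton should give the achiral 6-(2,6,6-trimethylcyclohex-1-en-1-yl)hexane-2,4-dione F1. SnCl4 in CH2Cl2 (cation–enol cyclisation of the monocyclic precursor) should then give racemic trans-1-acetyl-5,5,8a-trimethyloctahydronaphthalen-2(1H)-one F2. Condensation with (R)-1-phenylethylamine (TsOH cat., PhMe, Dean–Stark) gives diastereomeric enaminones, from which (1Z,4aS,8aS)-5,5,8a-trimethyl-1-{1-[(1R)-1-phenylethylamino]ethylidene}octahydronaphthalen-2(1H)-one F3 is separated and hydrolysed (2 M HCl, THF). The route is rejoined at 11.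

2. Step 13. The dienophile is only singly activated and the diene terminus is fully substituted, so a thermal [1,5]-hydrogen shift of the Z-substituted diene or decomposition may outrun the cycloaddition. The fallback sets out from 14 and uses a doubly activated dienophile.
   - Maleic anhydride (Et3N, CH2Cl2) gives the maleate half ester F4.
   - N,O-bis(trimethylsilyl)acetamide converts F4 into its trimethylsilyl ester F5.
   - Heating F5 (PhMe, 110 °C) should give the cycloadduct F6 with the same tether-controlled stereochemistry.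
   - TBAF/AcOH frees the keto acid lactone F7.
   - EtSH, DCC, DMAP gives the S-ethyl thioester F8.
   - Fukuyama reduction (Et3SiH, Pd/C) gives the keto aldehyde lactone F9.
   - HC(OEt)3, PPTS, EtOH converts F9 into the diethyl acetal, and the route is rejoined at 20.

3. Step 9. Transmetalation at the hindered tetrasubstituted dienyl triflate may be slow and protodestannylation of the stannane may win. The fallback sets out from 13: palladium-catalysed methoxycarbonylation (Pd(OAc)2, dppp, CO, MeOH, Et3N, DMF, 60 °C) gives methyl (4aS,8aS)-1-{1-[(tert-butyldimethylsilyl)oxy]ethenyl}-5,5,8a-trimethyl-3,4,4a,5,6,7,8,8a-octahydronaphthalene-2-carboxylate F10, and DIBAL (CH2Cl2, −78 °C), which spares the silyl enol ether, reduces it to the allylic alcohol. The route is rejoined at 14.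

Further compounds
F1 | step 6 | 6-(2,6,6-trimethylcyclohex-1-en-1-yl)hexane-2,4-dione | CC(=O)CC(=O)CCC1=C(C)CCCC1(C)C
F2 | step 6 | racemic trans-1-acetyl-5,5,8a-trimethyloctahydronaphthalen-2(1H)-one (racemate of 11) | CC(=O)C1C(=O)CCC2C(C)(C)CCCC12C
F3 | step 6 | (1Z,4aS,8aS)-5,5,8a-trimethyl-1-{1-[(1R)-1-phenylethylamino]ethylidene}octahydronaphthalen-2(1H)-one | C/C(N[C@H](C)c1ccccc1)=C1/C(=O)CC[C@H]2C(C)(C)CCC[C@]12C
F4 | step 13 | (2Z)-4-{[(4aS,8aS)-1-{1-[(tert-butyldimethylsilyl)oxy]ethenyl}-5,5,8a-trimethyl-3,4,4a,5,6,7,8,8a-octahydronaphthalen-2-yl]methoxy}-4-oxobut-2-enoic acid | C=C(O[Si](C)(C)C(C)(C)C)C1=C(COC(=O)/C=C\C(=O)O)CC[C@H]2C(C)(C)CCC[C@]12C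
F5 | step 13 | trimethylsilyl ester of F4 | C=C(O[Si](C)(C)C(C)(C)C)C1=C(COC(=O)/C=C\C(=O)O[Si](C)(C)C)CC[C@H]2C(C)(C)CCC[C@]12C
F6 | step 13 | cycloadduct: Δ9(11) 11-O-TBS enol ether with cis C15(=O)–O–C17 γ-lactone and 13β-trimethylsilyl carboxylate | CC(C)(C)[Si](C)(C)OC1=C2[C@@]3(C)CCCC(C)(C)[C@@H]3CC[C@]24COC(=O)[C@@H]4[C@H](C(=O)O[Si](C)(C)C)C1
F7 | step 13 | keto acid lactone: 11-oxo tricycle with cis C15(=O)–O–C17 γ-lactone and 13β-carboxylic acid | O=C1C[C@@H](C(=O)O)[C@H]2C(=O)OC[C@@]32CC[C@H]4C(C)(C)CCC[C@]4(C)[C@@H]13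
F8 | step 13 | S-ethyl thioester of F7 | O=C1C[C@@H](C(=O)SCC)[C@H]2C(=O)OC[C@@]32CC[C@H]4C(C)(C)CCC[C@]4(C)[C@@H]13
F9 | step 13 | keto aldehyde lactone: 13β-formyl analogue of F7 | O=C1C[C@@H](C=O)[C@H]2C(=O)OC[C@@]32CC[C@H]4C(C)(C)CCC[C@]4(C)[C@@H]13
F10 | step 9 | methyl (4aS,8aS)-1-{1-[(tert-butyldimethylsilyl)oxy]ethenyl}-5,5,8a-trimethyl-3,4,4a,5,6,7,8,8a-octahydronaphthalene-2-carboxylate | C=C(O[Si](C)(C)C(C)(C)C)C1=C(C(=O)OC)CC[C@H]2C(C)(C)CCC[C@]12C
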